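**Retrosynthetic overview**
1. Target 31 ⇐ methyl ester 30 ⇐ ring D closed last by SmI2 ketyl–alkyne cyclisation of the C13 ketone onto the C8 propargyl group of 29.
2. Ring A (1α,3β-diol) ⇐ 3β-hydroxy-1-ketone ⇐ 2β,3β-epoxy-1-ketone ⇐ enone 26 ⇐ intramolecular aldol condensation (C2–C3), after a formaldehyde aldol at C4 (C3–C4) and acetyl-anion addition with lactonisation at C10.
3. Key disconnection: C4–C5, by intermolecular Michael addition of diallyl methylmalonate 17 to the ring B/C enone ester 15.
4. Ring B ⇐ aldol condensation of diketo ester 14; C9–C10 ⇐ intermolecular aldol of the ring C vinylogous ester with acetaldehyde; ring C ⇐ Birch reductive alkylation of 3,5-dimethoxybenzoic acid, resolved at C8.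
5. Order of ring formation: C → B → lactone → A → D.

Assumption: atoms carry the gibberellane numbers they have in the target (C1–C19); α is the face of the C19→C10 lactone bridge, β the opposite face (H5, H9, C15); the target SMILES is read as the 1α,3β,13-triol; where a name says "epimers", that centre is erased later and is left undefined in the SMILES.

**Route**

Step 1
Reactants: 1 3,5-dimethoxybenzoic acid; 2 3-bromo-1-(trimethylsilyl)prop-1-yne
Product: 3 3,5-dimethoxy-1-[3-(trimethylsilyl)prop-2-yn-1-yl]cyclohexa-2,5-diene-1-carboxylic acid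
Conditions: Li (3.2 equiv), NH3(l)/THF, −78 °C; piperylene; then 2, −78 °C to rt; cold dilute HCl to pH 4
Reagents that add atoms: none
Why: Birch reduction gives the carboxylate-stabilised cyclohexadienyl dianion, which is C-alkylated at the ipso carbon by the propargylic bromide (Birch reductive alkylation); the product is symmetric, so no stereocentre arises.

Step 2
Reactants: 3 diene acid
Product: 4 racemic 3-methoxy-5-oxo-1-[3-(trimethylsilyl)prop-2-yn-1-yl]cyclohex-3-ene-1-carboxylic acid
Conditions: 0.5 M HCl, THF, 0 °C, 1 h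
Reagents that add atoms: water, O
Why: The first enol ether hydrolyses much faster than the conjugated 3-methoxyenone that results, so mild acid stops at the vinylogous ester (chemoselective enol ether hydrolysis); the product is racemic at C8.

Step 3
Reactants: 4 racemic vinylogous ester acid
Product: 5 (S)-3-methoxy-5-oxo-1-[3-(trimethylsilyl)prop-2-yn-1-yl]cyclohex-3-ene-1-carboxylic acid
Conditions: 1-phenylethylamine (0.55 equiv; whichever enantiomer gives the less soluble salt of the (S)-acid), EtOAc/EtOH, two recrystallisations; 1 M KHSO4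
Reagents that add atoms: none
Why: Classical resolution by diastereomeric salt crystallisation fixes the absolute configuration at C8, the only stereocentre; the unwanted enantiomer can be recycled because full acid hydrolysis gives the achiral 1,3-dione.

Step 4
Reactants: 5 (S)-acid
Product: 7 cis-fused γ-lactone (C6 carbonyl–O–C10H(CH3)) on the ring C 3-methoxyenone with C10 epimers, via aldol hydroxy acid 6 (not isolated)
Conditions: LDA (2.2 equiv), THF, −78 °C; CH3CHO, −78 °C; AcOH; then TsOH (cat.), 4 Å sieves, PhH, 40 °C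
Reagents that add atoms: acetaldehyde, CC=O
Why: Kinetic α′-deprotonation of the vinylogous ester (Stork–Danheiser enolate of the carboxylate dianion) and intermolecular aldol addition to acetaldehyde form C9–C10; acid-catalysed lactonisation, with equilibration at the epimerisable C9, gives the cis-fused lactone (H9 syn to the C8 propargyl group).

Step 5
Reactants: 7 enol-ether keto lactone
Product: 9 cis-fused enone lactone (C13 ketone with C11=C12), via allylic alcohol 8 (not isolated)
Conditions: NaBH4, CeCl3·7H2O, MeOH, 0 °C to rt; then 1 M HCl, THF, rt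
Reagents that add atoms: water, O
Why: Luche 1,2-reduction of the vinylogous ester carbonyl, then acid-induced enol ether hydrolysis and dehydration (Stork–Danheiser transposition), moves the ketone to C13 and removes the C11 oxygen; the γ-lactone is inert to NaBH4/CeCl3.

Step 6
Reactants: 9 enone lactone
Product: 10 saturated C13 ketone lactone
Conditions: [(Ph3P)CuH]6 (0.4 equiv), H2O (2 equiv), PhH, rt
Reagents that add atoms: none
Why: Copper hydride conjugate reduction (Stryker reduction) delivers hydride only to the enone β-carbon C11 and leaves the lactone and the silyl alkyne untouched.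

Step 7
Reactants: 10 keto lactone
Product: 11 C13 ethylene ketal of 10
Conditions: HOCH2CH2OH, PPTS (cat.), PhH, reflux, Dean–Stark
Reagents that add atoms: ethylene glycol, OCCO
Why: Acid-catalysed ketalisation protects the C13 ketone from the organolithium and enolate chemistry that follows.

Step 8
Reactants: 11 ketal lactone
Product: 12 hydroxy enone (C8–C(=O)–C(OMe)=CH2 and C9–CH(OH)CH3; in equilibrium with its hemiketal)
Conditions: CH2=C(OMe)Li (2 equiv; from methyl vinyl ether and t-BuLi), THF, −78 °C; then H2O
Reagents that add atoms: 1-methoxyvinyllithium, [Li]C(=C)OC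
Why: Acyl substitution of the lactone by the acyl-anion equivalent stops after one addition because the tetrahedral lithium lactolate is stable at −78 °C; this frees the C10 carbinol and turns C6 into a masked α-keto ester.

Step 9
Reactants: 12 hydroxy enone
Product: 13 diketone with C9 acetyl and C8 2-methoxyacryloyl groups
Conditions: Dess–Martin periodinane, NaHCO3, CH2Cl2, rt
Reagents that add atoms: none
Why: Dess–Martin oxidation of the secondary C10 alcohol (drained from the hemiketal equilibrium) gives the C9 acetyl group; the buffered conditions spare the enol ether and ketal.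

Step 10
Reactants: 13 methoxy enone diketone
Product: 14 methyl α-keto ester (C8–C(=O)–CO2Me) with C9 acetyl
Conditions: O3, CH2Cl2/MeOH, −78 °C, stopped at consumption of 13; Me2S
Reagents that add atoms: ozone, [O-][O+]=O
Why: Ozonolysis cleaves the electron-rich 2-methoxyvinyl double bond far faster than the silyl alkyne and leaves the methoxy-bearing carbon as a methyl ester, so C6 is now a ketone carrying C7 as CO2Me.

Step 11
Reactants: 14 diketo ester
Product: 15 ring B/C enone ester (C10 ketone, C5=C6 with CO2Me on C6, cis ring fusion, C13 ketal, C8 CH2C≡CSiMe3)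
Conditions: piperidine (0.3 equiv), AcOH (0.3 equiv), PhH, 60 °C
Reagents that add atoms: none
Why: Intramolecular aldol condensation of the methyl ketone (C5) with the non-enolisable α-keto ester carbonyl (C6) closes ring B, and the epimerisable C9 settles in the more stable cis ring fusion (H9 syn to the C8 propargyl group).

Step 12
Reactants: 16 methylmalonic acid
Product: 17 diallyl methylmalonate
Conditions: allyl bromide (2.2 equiv), K2CO3, DMF, rt
Reagents that add atoms: allyl bromide, C=CCBr
Why: Double SN2 O-alkylation of the dicarboxylate gives a malonate donor whose ester groups can later be removed under neutral conditions.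

Step 13
Reactants: 15 enone ester; 17 diallyl methylmalonate
Product: 18 Michael adduct (C5 carries α-C(CH3)(CO2allyl)2, C6 carries β-CO2Me)
Conditions: 17 (3 equiv), Cs2CO3 (0.2 equiv), MeCN, rt to 40 °C
Reagents that add atoms: none
Why: Intermolecular Michael addition of the soft malonate anion occurs at C5, the only unhindered acceptor carbon (C6 is fully substituted and flanked by quaternary C8), forming C4–C5; reversibility and the enolisable C5 and C6 let the adduct relax to the trans arrangement with the C6 ester on the convex β face and C4 on the α face.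

Step 14
Reactants: 18 Michael adduct
Product: 20 γ-lactone allyl ester (C19(=O)–O–C10; C4 bears CH3 and CO2allyl as C4 epimers; C10 bears β-C(OEt)=CH2), via tertiary carbinol 19 (not isolated)
Conditions: CH2=C(OEt)Li (from ethyl vinyl ether and t-BuLi), CeCl3, THF, −78 °C; then rt, 2 h; H2O
Reagents that add atoms: 1-ethoxyvinyllithium, [Li]C(=C)OCC
Why: The organocerium acetyl-anion equivalent adds 1,2 to the hindered, enolisable C10 ketone from the β face, anti to C4 on C5 and to C11 on C9; the α-alkoxide is cis to the malonate and lactonises onto one allyl ester, closing the C19→C10 lactone.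

Step 15
Reactants: 20 lactone allyl ester
Product: 22 C4–H lactone (C4 epimers), via lactone acid 21 (not isolated)
Conditions: Pd(PPh3)4 (5 mol %), morpholine (3 equiv), THF, rt; then 60 °C
Reagents that add atoms: none
Why: Zerovalent palladium transfers the allyl group to morpholine (Tsuji–Trost deallylation) and the resulting malonic half acid loses CO2 on warming; the C4 configuration is reset in the next step.

Step 16
Reactants: 22 C4–H lactone
Product: 23 C4 hydroxymethyl lactone (C4 bears β-CH3 as C18 and CH2OH as C3)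
Conditions: LDA (1.3 equiv), THF, −78 °C; CH2O (gas), −78 to −40 °C; then H2O
Reagents that add atoms: formaldehyde, C=O
Why: The lactone enolate (more acidic than the hindered C6 ester position) adds to formaldehyde in an intermolecular aldol reaction on its convex face, anti to ring B and syn to H5 and the C10 side chain; this places C3 on the side of C1 and the methyl group on the concave face, as in the target.

Step 17
Reactants: 23 hydroxymethyl lactone
Product: 24 C3 aldehyde
Conditions: Dess–Martin periodinane, NaHCO3, CH2Cl2, 0 °C to rt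
Reagents that add atoms: none
Why: Dess–Martin oxidation converts the neopentyl primary alcohol into the non-enolisable aldehyde without touching the enol ether or ketal under buffered conditions.

Step 18
Reactants: 24 aldehyde
Product: 26 ring A enone (1-oxo-2-ene, C13 ketone free), via keto aldehyde 25 (not isolated)
Conditions: TsOH·H2O (0.3 equiv), THF/H2O 10:1, 40 °C; then PhH, reflux, Dean–Stark
Reagents that add atoms: water, O
Why: Aqueous acid hydrolyses the enol ether to the C1 methyl ketone and the dioxolane to the C13 ketone; acid-catalysed intramolecular aldol condensation of the methyl ketone (C2) with the non-enolisable C3 aldehyde then closes ring A.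

Step 19
Reactants: 26 ring A enone
Product: 27 2β,3β-epoxy-1-ketone with the terminal alkyne freed
Conditions: 30% H2O2, K2CO3, MeOH, 0 °C
Reagents that add atoms: hydrogen peroxide, OO
Why: Weitz–Scheffer nucleophilic epoxidation adds hydroperoxide to C3 from the β face because the α face of ring A is covered by the lactone bridge, setting the C3–O bond β; K2CO3/MeOH also removes the alkynyl silyl group.

Step 20
Reactants: 27 epoxy ketone
Product: 28 3β-hydroxy-1-ketone
Conditions: Cp2TiCl (2.5 equiv; from Cp2TiCl2 and Zn), THF/MeOH, −78 to −20 °C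
Reagents that add atoms: none
Why: The trivalent titanium reagent opens the epoxy ketone homolytically at the Cα–O bond (C2) and the titanium enolate is protonated, leaving the β C3–O bond intact (reductive epoxy ketone opening); it does not reduce the α-acyloxy ketone or the C13 ketone.

Step 21
Reactants: 28 3β-hydroxy-1-ketone
Product: 29 1α,3β-diol (C13 ketone, C8 propargyl)
Conditions: Me4NBH(OAc)3 (5 equiv), MeCN/AcOH 1:1, −25 °C
Reagents that add atoms: none
Why: Evans–Saksena reduction: the axial 3β-hydroxyl binds boron and delivers hydride intramolecularly to the β face of the C1 ketone, giving the anti 1,3-diol (1α-OH); the undirected C13 ketone is not reduced.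

Step 22
Reactants: 29 keto alkyne diol
Product: 30 methyl ester of the target
Conditions: SmI2 (3 equiv), HMPA, t-BuOH, THF, 0 °C to rt
Reagents that add atoms: none
Why: SmI2 forms the C13 ketyl, which adds 5-exo-dig to the terminal alkyne (ketyl–alkyne reductive cyclisation); this closes ring D with the bridgehead tertiary alcohol and exocyclic methylene, the C13 configuration being dictated by the C8 tether.

Step 23
Reactants: 30 methyl ester
Product: 31 target CNP0252949.2
Conditions: n-PrSLi (5 equiv), HMPA, rt; cold dilute HCl to pH 3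
Reagents that add atoms: none
Why: SN2 demethylation of the hindered methyl ester by thiolate frees the C7 acid without exposing the 3β-hydroxy lactone to hydroxide, which would epimerise C3 by retro-aldol.

**Compound list**
1 | 3,5-dimethoxybenzoic acid | COc1cc(OC)cc(C(=O)O)c1 | starting material
2 | 3-bromo-1-(trimethylsilyl)prop-1-yne | C[Si](C)(C)C#CCBr | starting material
3 | 3,5-dimethoxy-1-[3-(trimethylsilyl)prop-2-yn-1-yl]cyclohexa-2,5-diene-1-carboxylic acid (achiral) | COC1=CC(CC#C[Si](C)(C)C)(C(=O)O)C=C(OC)C1 | intermediate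
4 | racemic 3-methoxy-5-oxo-1-[3-(trimethylsilyl)prop-2-yn-1-yl]cyclohex-3-ene-1-carboxylic acid | COC1=CC(=O)CC(CC#C[Si](C)(C)C)(C(=O)O)C1 | intermediate
5 | (S)-3-methoxy-5-oxo-1-[3-(trimethylsilyl)prop-2-yn-1-yl]cyclohex-3-ene-1-carboxylic acid | COC1=CC(=O)C[C@@](CC#C[Si](C)(C)C)(C(=O)O)C1 | intermediate
6 | (1S)-2-(1-hydroxyethyl)-5-methoxy-3-oxo-1-[3-(trimethylsilyl)prop-2-yn-1-yl]cyclohex-4-ene-1-carboxylic acid, epimers at C9 and C10 (not isolated) | COC1=CC(=O)C(C(C)O)[C@@](CC#C[Si](C)(C)C)(C(=O)O)C1 | intermediate
7 | cis-fused γ-lactone (C6(=O)–O–C10H(CH3)) on the ring C 3-methoxyenone (C11 ketone, C12=C13–OMe); H9 syn to the C8 CH2C≡CSiMe3 group; C10 epimers | COC1=CC(=O)[C@H]2C(C)OC(=O)[C@@]2(CC#C[Si](C)(C)C)C1 | intermediate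
8 | C11 allylic alcohol of 7 (not isolated) | COC1=CC(O)[C@H]2C(C)OC(=O)[C@@]2(CC#C[Si](C)(C)C)C1 | intermediate
9 | cis-fused enone lactone (C13 ketone, C11=C12); C10 epimers | O=C1C=C[C@H]2C(C)OC(=O)[C@@]2(CC#C[Si](C)(C)C)C1 | intermediate
10 | saturated C13 ketone lactone; C10 epimers | O=C1CC[C@H]2C(C)OC(=O)[C@@]2(CC#C[Si](C)(C)C)C1 | intermediate
11 | C13 ethylene ketal of 10; C10 epimers | O1CCOC12CC[C@H]3C(C)OC(=O)[C@@]3(CC#C[Si](C)(C)C)C2 | intermediate
12 | hydroxy enone: C8–C(=O)–C(OMe)=CH2, C9–CH(OH)CH3 (C10 epimers), C13 ketal; drawn in the open form | COC(=C)C(=O)[C@@]1(CC#C[Si](C)(C)C)CC2(OCCO2)CC[C@H]1C(C)O | intermediate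
13 | diketone: C9 acetyl, C8 2-methoxyacryloyl, C13 ketal | COC(=C)C(=O)[C@@]1(CC#C[Si](C)(C)C)CC2(OCCO2)CC[C@H]1C(C)=O | intermediate
14 | methyl α-keto ester: C8–C(=O)–CO2Me, C9 acetyl, C13 ketal | COC(=O)C(=O)[C@@]1(CC#C[Si](C)(C)C)CC2(OCCO2)CC[C@H]1C(C)=O | intermediate
15 | ring B/C enone ester: cis-fused hydrindenone with C10 ketone, C5=C6, CO2Me on C6, H9 β, C8 β-CH2C≡CSiMe3, C13 ethylene ketal | COC(=O)C1=CC(=O)[C@@H]2CCC3(OCCO3)C[C@]12CC#C[Si](C)(C)C | intermediate
16 | methylmalonic acid | CC(C(=O)O)C(=O)O | starting material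
17 | diallyl methylmalonate | CC(C(=O)OCC=C)C(=O)OCC=C | intermediate
18 | Michael adduct: C5 α-C(CH3)(CO2allyl)2, H5 β, C6 β-CO2Me, C10 ketone | COC(=O)[C@H]1[C@H](C(C)(C(=O)OCC=C)C(=O)OCC=C)C(=O)[C@@H]2CCC3(OCCO3)C[C@]12CC#C[Si](C)(C)C | intermediate
19 | C10 tertiary carbinol: α-OH, β-C(OEt)=CH2 (not isolated) | COC(=O)[C@H]1[C@H](C(C)(C(=O)OCC=C)C(=O)OCC=C)[C@@](O)(C(=C)OCC)[C@@H]2CCC3(OCCO3)C[C@]12CC#C[Si](C)(C)C | intermediate
20 | C19→C10 γ-lactone; C4 bears CH3 and CO2allyl (C4 epimers); C10 β-C(OEt)=CH2; C6 β-CO2Me | COC(=O)[C@H]1[C@@H]2C(C)(C(=O)OCC=C)C(=O)O[C@]2(C(=C)OCC)[C@@H]3CCC4(OCCO4)C[C@]13CC#C[Si](C)(C)C | intermediate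
21 | lactone acid (C4 CO2H) from 20 (not isolated) | COC(=O)[C@H]1[C@@H]2C(C)(C(=O)O)C(=O)O[C@]2(C(=C)OCC)[C@@H]3CCC4(OCCO4)C[C@]13CC#C[Si](C)(C)C | intermediate
22 | C4–H lactone (C4 bears H and CH3; C4 epimers) | COC(=O)[C@H]1[C@@H]2C(C)C(=O)O[C@]2(C(=C)OCC)[C@@H]3CCC4(OCCO4)C[C@]13CC#C[Si](C)(C)C | intermediate
23 | C4 hydroxymethyl lactone: C4 bears β-CH3 (C18) and CH2OH (C3) | COC(=O)[C@H]1[C@@H]2[C@@](C)(CO)C(=O)O[C@]2(C(=C)OCC)[C@@H]3CCC4(OCCO4)C[C@]13CC#C[Si](C)(C)C | intermediate
24 | C3 aldehyde of 23 | COC(=O)[C@H]1[C@@H]2[C@@](C)(C=O)C(=O)O[C@]2(C(=C)OCC)[C@@H]3CCC4(OCCO4)C[C@]13CC#C[Si](C)(C)C | intermediate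
25 | keto aldehyde: C1 methyl ketone, C3 aldehyde, C13 ketone (not isolated) | COC(=O)[C@H]1[C@@H]2[C@@](C)(C=O)C(=O)O[C@]2(C(C)=O)[C@@H]3CCC(=O)C[C@]13CC#C[Si](C)(C)C | intermediate
26 | ring A enone: 1-oxo-2-ene 19,10-lactone 7-methyl ester, C13 ketone, C8 CH2C≡CSiMe3 | COC(=O)[C@H]1[C@@H]2[C@@]3(C)C=CC(=O)[C@@]2(OC3=O)[C@@H]2CCC(=O)C[C@]12CC#C[Si](C)(C)C | intermediate
27 | 2β,3β-epoxy-1-ketone, C8 propargyl (terminal alkyne) | COC(=O)[C@H]1[C@@H]2[C@@]3(C)[C@H]4O[C@H]4C(=O)[C@@]2(OC3=O)[C@@H]2CCC(=O)C[C@]12CC#C | intermediate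
28 | 3β-hydroxy-1-ketone | COC(=O)[C@H]1[C@@H]2[C@@]3(C)[C@@H](O)CC(=O)[C@@]2(OC3=O)[C@@H]2CCC(=O)C[C@]12CC#C | intermediate
29 | 1α,3β-diol with C13 ketone and C8 propargyl | COC(=O)[C@H]1[C@@H]2[C@@]3(C)[C@@H](O)C[C@H](O)[C@@]2(OC3=O)[C@@H]2CCC(=O)C[C@]12CC#C | intermediate
30 | methyl ester of the target (1α,3β,13-trihydroxy-16-ene 19,10-lactone 7-methyl ester) | C=C1C[C@]23C[C@@]1(O)CC[C@H]2[C@@]12OC(=O)[C@@](C)([C@H]1[C@@H]3C(=O)OC)[C@@H](O)C[C@@H]2O | intermediate
31 | CNP0252949.2: 1α,3β,13-trihydroxy-20-norgibberell-16-ene-7,19-dioic acid 19,10-lactone | C=C1C[C@]23C[C@@]1(O)CC[C@H]2[C@@]12OC(=O)[C@@](C)([C@H]1[C@@H]3C(=O)O)[C@@H](O)C[C@@H]2O | target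

**Summary**
Total step count: 23. Longest linear sequence: 22 steps (1 → 31 through steps 1–11 and 13–23); step 12 is a one-step branch.

The three steps most likely to fail:

Step 13 (intermolecular Michael addition). The acceptor is congested and the C5/C6 configuration rests on equilibration. The fallback tethers the nucleophile. It sets out from 15: CH2=C(OEt)Li/CeCl3 is added to the C10 ketone first (β face) to give the tertiary carbinol F1. Its hydroxyl is acylated with allyl 3-chloro-2-methyl-3-oxopropanoate (Et3N, DMAP, CH2Cl2) to give the mixed malonate F2. Cs2CO3 in MeCN then closes the lactone by intramolecular 5-exo Michael addition onto C5, which forces C4 onto the α face. The fallback comes back to the route at 20.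

Step 16 (aldol of the lactone enolate with formaldehyde). Deprotonation could compete at C6, or the facial selectivity at C4 could be poor. The fallback forms C2–C3 first and lets ring closure set C4. It sets out from 22: oxalic acid in wet THF at 0 °C cleaves only the enol ether, giving the methyl ketone F3. Heating with t-BuOCH(NMe2)2 gives the enaminone F4. KHMDS in THF (−78 to 0 °C) generates the lactone enolate, which adds to C3 and expels dimethylamide (6-endo addition–elimination); only the correct C4 configuration can cyclise. Aqueous HCl work-up removes the dioxolane, and the fallback comes back to the route at 26.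

Step 22 (late ketyl–alkyne cyclisation). Simple reduction of the C13 ketone or poor conformational access could intervene. The fallback replaces the radical closure by a polar one. It sets out from 29: Markovnikov hydroiodination of the terminal alkyne (NaI, Me3SiCl, H2O, MeCN, 0 °C) gives the 2-iodoallyl ketone F5. Intramolecular Nozaki–Hiyama–Kishi addition of the alkenylchromium species to the C13 ketone (CrCl2, NiCl2 cat., DMF) then closes ring D, and the fallback comes back to the route at 30.

Further compounds
F1 | step 13 | C10 tertiary carbinol of 15 (α-OH, β-C(OEt)=CH2, C5=C6 retained) | COC(=O)C1=C[C@@](O)(C(=C)OCC)[C@@H]2CCC3(OCCO3)C[C@]12CC#C[Si](C)(C)C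
F2 | step 13 | O10 allyl methylmalonate ester of F1 | COC(=O)C1=C[C@@](OC(=O)C(C)C(=O)OCC=C)(C(=C)OCC)[C@@H]2CCC3(OCCO3)C[C@]12CC#C[Si](C)(C)C
F3 | step 16 | C1 methyl ketone of 22 (enol ether hydrolysed, ketal kept, C4 epimers) | COC(=O)[C@H]1[C@@H]2C(C)C(=O)O[C@]2(C(C)=O)[C@@H]3CCC4(OCCO4)C[C@]13CC#C[Si](C)(C)C
F4 | step 16 | enaminone of F3 (C1(=O)–CH=CH–NMe2) | COC(=O)[C@H]1[C@@H]2C(C)C(=O)O[C@]2(C(=O)/C=C/N(C)C)[C@@H]3CCC4(OCCO4)C[C@]13CC#C[Si](C)(C)C
F5 | step 22 | 2-iodoallyl ketone from 29 (C8–CH2–C(I)=CH2) | COC(=O)[C@H]1[C@@H]2[C@@]3(C)[C@@H](O)C[C@H](O)[C@@]2(OC3=O)[C@@H]2CCC(=O)C[C@]12CC(I)=C
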